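**Plan**
- Retrosynthesis: the two aryl O–CH2OMe bonds (MOM ethers on O5 and O7) are cut first, then the C2–H bond (flavanone back to the flat flavone). A single cut through the three ring C bonds C4a–C4, C4–C3 and O1–C2 then leaves a ring A ortho-iodophenol, carbon monoxide and a ring B arylacetylene.
- Enabling feature: C4 is one carbonyl carbon standing between C4a of ring A and the C3–C2 pair that carries ring B, and O1 is the ring A oxygen lying between C4a and the prenylated C8. Ring C is therefore exactly iodophenol + CO + alkyne.
- Forward order: the pyran ring of the ring B chromene is made first (propargyl ether Claisen cascade) and the aldehyde is homologated to the alkyne. Ring A is dressed from phloroglucinol (bis-MOM, iodination, C-prenylation), and ring C closes last in the carbonylative annulation.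
- Stereochemistry: C2 is the only stereocenter. It is set after the annulation by ligand-controlled conjugate addition of copper hydride to the Re face of C2 of the flavone (2S), and the final acid deprotection does not touch it.

Key step: step 8

Assumption: (S)-DTBM-SEGPHOS is written as the ligand enantiomer expected to deliver hydride to the Re face of C2; the assignment rests on analogy, and the mirror-image ligand takes its place if the sense proves opposite.

Prenyl = 3-methylbut-2-en-1-yl throughout.

**Step 1**
Reactants: 1 4-hydroxybenzaldehyde; 2 prenyl bromide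
Product: 3 4-hydroxy-3-prenylbenzaldehyde
Conditions: 10% aq. KOH, rt; then dil. HCl
Reagents that add atoms: none
Why: Phenoxide C-alkylation (ortho-prenylation) in water, where hydrogen bonding to the phenoxide oxygen steers the ambident anion towards carbon; the para position is blocked by the formyl group, and the O-prenyl ether by-product should be separable by chromatography.

**Step 2**
Reactants: 3 4-hydroxy-3-prenylbenzaldehyde; 4 3-chloro-3-methylbut-1-yne
Product: 5 4-[(2-methylbut-3-yn-2-yl)oxy]-3-prenylbenzaldehyde
Conditions: K2CO3, KI, CuI (cat.), acetone, reflux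
Reagents that add atoms: none
Why: Copper-assisted propargylic substitution of the tertiary propargyl chloride by the phenoxide, the standard entry to aryl 1,1-dimethylpropargyl ethers; aldehyde and prenyl group are inert.

**Step 3**
Reactants: 5 4-[(2-methylbut-3-yn-2-yl)oxy]-3-prenylbenzaldehyde
Product: 8 2,2-dimethyl-8-prenyl-2H-chromene-6-carbaldehyde, via allenylphenol 6 (not isolated), via quinone methide 7 (not isolated)
Conditions: PhNEt2, 190 °C
Reagents that add atoms: none
Why: Aromatic propargyl Claisen rearrangement to the only free ortho carbon gives allenylphenol 6 after tautomerization, and a [1,5]-hydrogen shift to ortho-quinone methide 7 followed by oxa-6π electrocyclization closes the 2,2-dimethyl-2H-pyran ring.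

**Step 4**
Reactants: 8 2,2-dimethyl-8-prenyl-2H-chromene-6-carbaldehyde
Product: 9 6-ethynyl-2,2-dimethyl-8-prenyl-2H-chromene
Conditions: dimethyl (1-diazo-2-oxopropyl)phosphonate, K2CO3, MeOH, rt
Reagents that add atoms: dimethyl (1-diazo-2-oxopropyl)phosphonate (Ohira–Bestmann reagent), COP(=O)(OC)C(=[N+]=[N-])C(C)=O
Why: Seyferth–Gilbert homologation in the Ohira–Bestmann variant: methanolysis of the reagent gives the diazomethylphosphonate anion, which olefinates the aldehyde, and loss of N2 with 1,2-hydrogen shift gives the terminal alkyne under conditions mild enough for the chromene and prenyl alkenes.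

**Step 5**
Reactants: 10 phloroglucinol
Product: 11 3,5-bis(methoxymethoxy)phenol
Conditions: MOMCl (2.0 equiv), i-Pr2NEt, DMF, 0 °C → rt
Reagents that add atoms: chloromethyl methyl ether (MOMCl), COCCl
Why: Base-mediated O-alkylation with MOMCl; the three hydroxyls are equivalent, so only the degree of alkylation needs control (mono- and tris-ethers removed and recycled), and the oxygen that stays free is fixed before any carbon substituent is present.

**Step 6**
Reactants: 11 3,5-bis(methoxymethoxy)phenol
Product: 12 2-iodo-3,5-bis(methoxymethoxy)phenol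
Conditions: NIS (1.0 equiv), CH2Cl2, −40 → 0 °C
Reagents that add atoms: N-iodosuccinimide, O=C1CCC(=O)N1I
Why: Electrophilic aromatic iodination; the two carbons ortho to the free hydroxyl are equivalent and should be preferred over C4, which is shielded by two flanking MOM ethers, while one equivalent of NIS at low temperature limits di-iodination.

**Step 7**
Reactants: 12 2-iodo-3,5-bis(methoxymethoxy)phenol; 2 prenyl bromide
Product: 13 2-iodo-3,5-bis(methoxymethoxy)-6-prenylphenol
Conditions: NaH, toluene, 0 °C → rt
Reagents that add atoms: none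
Why: Ortho-C-alkylation of the sodium phenoxide as a tight ion pair in toluene (sodium bridging the oxygen and the departing bromide), possible only at C6 because the other ortho carbon carries iodine; the free hydroxyl thereby lies between iodine and prenyl.

**Step 8**
Reactants: 13 2-iodo-3,5-bis(methoxymethoxy)-6-prenylphenol; 14 carbon monoxide; 9 6-ethynyl-2,2-dimethyl-8-prenyl-2H-chromene
Product: 17 2-(2,2-dimethyl-8-prenyl-2H-chromen-6-yl)-5,7-bis(methoxymethoxy)-8-prenyl-4H-chromen-4-one, via ynone 15 (not isolated), via enaminone 16 (not isolated)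
Conditions: PdCl2(PPh3)2 (5 mol %), CO (20 bar), Et2NH, 120 °C
Reagents that add atoms: none
Why: Zerovalent palladium, formed from PdCl2(PPh3)2 under CO and amine, inserts into the C4a–I bond of 13, migratory insertion of CO gives the aroyl complex of divalent palladium, and amine-assisted transfer of the acetylide of 9 followed by reductive elimination gives ynone 15 (bonds C4a–C4 and C4–C3). Diethylamine then adds to C2 of the ynone to give enaminone 16, and the C8a hydroxyl attacks C2 in an addition–elimination that expels the amine and forms O1–C2. The closest known reaction is the PdCl2(PPh3)2-catalysed carbonylative annulation of ortho-iodophenols with terminal arylacetylenes to flavones. Ring C closes in the 6-endo mode with respect to the former triple bond, and the 5-exo closure to an aurone is excluded because the enaminone offers only C2 as electrophilic carbon. No stereocenter is formed; the step needs CO insertion ahead of alkyne coupling, which the CO pressure and the ready migration of the electron-rich aryl group onto CO should secure, and closure through one defined oxygen, which is secured by MOM ethers on the other two oxygens so that the hydroxyl flanked by prenyl becomes O1 and the prenyl group ends on C8.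

**Step 9**
Reactants: 17 2-(2,2-dimethyl-8-prenyl-2H-chromen-6-yl)-5,7-bis(methoxymethoxy)-8-prenyl-4H-chromen-4-one
Product: 19 (2S)-2-(2,2-dimethyl-8-prenyl-2H-chromen-6-yl)-5,7-bis(methoxymethoxy)-8-prenylchroman-4-one, via silyl enol ether 18 (not isolated)
Conditions: Cu(OAc)2 (5 mol %), (S)-DTBM-SEGPHOS (5.5 mol %), (EtO)2MeSiH, toluene, 0 °C → rt; then 1 M HCl, THF, 0 °C
Reagents that add atoms: none
Why: Asymmetric conjugate reduction with ligated copper hydride, known for 2-substituted chromen-4-ones: hydride adds to C2 of the only carbonyl-conjugated alkene, the chiral bisphosphine directing it to the Re face to set 2S, the copper enolate is turned over by the silane to silyl enol ether 18 (no alcohol additive, so the chromene alkene and the ketone are not reduced), and cold dilute acid releases the ketone without a free enolate that could open ring C.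

**Step 10**
Reactants: 19 (2S)-2-(2,2-dimethyl-8-prenyl-2H-chromen-6-yl)-5,7-bis(methoxymethoxy)-8-prenylchroman-4-one
Product: 20 maackiaflavanone B
Conditions: 3 M aq. HCl, MeOH, 45 °C
Reagents that add atoms: none
Why: Acid-catalysed acetal cleavage (transacetalization to methanol) of the two aryl MOM ethers; dilute acid at moderate temperature should spare the prenyl groups and the chromene, and C2 does not epimerize in the absence of base-induced ring opening.

**Compound list**
1 | 4-hydroxybenzaldehyde | O=Cc1ccc(O)cc1 | starting material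
2 | prenyl bromide (1-bromo-3-methylbut-2-ene) | CC(C)=CCBr | starting material
3 | 4-hydroxy-3-prenylbenzaldehyde | CC(C)=CCc1cc(C=O)ccc1O | intermediate
4 | 3-chloro-3-methylbut-1-yne | C#CC(C)(C)Cl | starting material
5 | 4-[(2-methylbut-3-yn-2-yl)oxy]-3-prenylbenzaldehyde | CC(C)=CCc1cc(C=O)ccc1OC(C)(C)C#C | intermediate
6 | 4-hydroxy-3-(3-methylbuta-1,2-dien-1-yl)-5-prenylbenzaldehyde (allenylphenol) | CC(C)=CCc1cc(C=O)cc(C=C=C(C)C)c1O | intermediate
7 | 3-(3-methylbut-2-en-1-ylidene)-4-oxo-5-prenylcyclohexa-1,5-diene-1-carbaldehyde (ortho-quinone methide) | CC(C)=CCC1=CC(C=O)=CC(=CC=C(C)C)C1=O | intermediate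
8 | 2,2-dimethyl-8-prenyl-2H-chromene-6-carbaldehyde | CC(C)=CCc1cc(C=O)cc2c1OC(C)(C)C=C2 | intermediate
9 | 6-ethynyl-2,2-dimethyl-8-prenyl-2H-chromene | CC(C)=CCc1cc(C#C)cc2c1OC(C)(C)C=C2 | intermediate
10 | phloroglucinol | Oc1cc(O)cc(O)c1 | starting material
11 | 3,5-bis(methoxymethoxy)phenol | COCOc1cc(O)cc(OCOC)c1 | intermediate
12 | 2-iodo-3,5-bis(methoxymethoxy)phenol | COCOc1cc(OCOC)c(I)c(O)c1 | intermediate
13 | 2-iodo-3,5-bis(methoxymethoxy)-6-prenylphenol | COCOc1cc(OCOC)c(CC=C(C)C)c(O)c1I | intermediate
14 | carbon monoxide | [C-]#[O+] | starting material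
15 | 3-(2,2-dimethyl-8-prenyl-2H-chromen-6-yl)-1-[2-hydroxy-4,6-bis(methoxymethoxy)-3-prenylphenyl]prop-2-yn-1-one | CC(C)=CCc1cc(C#CC(=O)c3c(OCOC)cc(OCOC)c(CC=C(C)C)c3O)cc2c1OC(C)(C)C=C2 | intermediate
16 | 3-(diethylamino)-3-(2,2-dimethyl-8-prenyl-2H-chromen-6-yl)-1-[2-hydroxy-4,6-bis(methoxymethoxy)-3-prenylphenyl]prop-2-en-1-one | CC(C)=CCc1cc(C(=CC(=O)c3c(OCOC)cc(OCOC)c(CC=C(C)C)c3O)N(CC)CC)cc2c1OC(C)(C)C=C2 | intermediate
17 | 2-(2,2-dimethyl-8-prenyl-2H-chromen-6-yl)-5,7-bis(methoxymethoxy)-8-prenyl-4H-chromen-4-one | CC(C)=CCc1cc(C2=CC(=O)c3c(OCOC)cc(OCOC)c(CC=C(C)C)c3O2)cc2c1OC(C)(C)C=C2 | intermediate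
18 | (2S)-4-{[diethoxy(methyl)silyl]oxy}-2-(2,2-dimethyl-8-prenyl-2H-chromen-6-yl)-5,7-bis(methoxymethoxy)-8-prenyl-2H-chromene | CC(C)=CCc1cc([C@@H]2C=C(O[Si](C)(OCC)OCC)c3c(OCOC)cc(OCOC)c(CC=C(C)C)c3O2)cc2c1OC(C)(C)C=C2 | intermediate
19 | (2S)-2-(2,2-dimethyl-8-prenyl-2H-chromen-6-yl)-5,7-bis(methoxymethoxy)-8-prenylchroman-4-one | CC(C)=CCc1cc([C@@H]2CC(=O)c3c(OCOC)cc(OCOC)c(CC=C(C)C)c3O2)cc2c1OC(C)(C)C=C2 | intermediate
20 | maackiaflavanone B, (2S)-2-(2,2-dimethyl-8-prenyl-2H-chromen-6-yl)-5,7-dihydroxy-8-prenylchroman-4-one | CC(C)=CCc1cc([C@@H]2CC(=O)c3c(O)cc(O)c(CC=C(C)C)c3O2)cc2c1OC(C)(C)C=C2 | target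

**Step count**
Total: 10 steps. Longest linear sequence: 7 steps (steps 1–4, then 8–10); the ring A branch (steps 5–7) joins at step 8.

**Steps most likely to fail**

Step 8. The alkyne may couple before CO inserts, diethylamine may capture the aroyl palladium as an amide, or oxidative addition at the doubly ortho-substituted, electron-rich C–I bond may be too slow. The fallback forms the same ynone without palladium and sets out from 9 and 13. Alkyne 9 is deprotonated with n-BuLi and formylated with DMF (THF, −78 °C, buffered quench) to give 3-(2,2-dimethyl-8-prenyl-2H-chromen-6-yl)prop-2-ynal F1. Iodophenol 13 is converted into its magnesium phenoxide with MeMgCl and subjected to iodine–magnesium exchange with i-PrMgCl·LiCl (THF, −20 °C → rt). The resulting aryl Grignard reagent is added to F1 to give the racemic propargylic alcohol F2. MnO2 in CH2Cl2 should oxidize F2 to ynone 15, where the fallback comes back to the route; Et2NH in EtOH at 50 °C then closes 15 through 16 to 17.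

Step 9. The β-aryl vinylogous ester may react sluggishly with copper hydride, facial discrimination may be insufficient, 1,2-reduction may compete, or the copper enolate may open ring C by β-elimination of the C8a phenoxide. The fallback separates reduction from stereocontrol and sets out from 17. Conjugate reduction with LiBH(s-Bu)3 (THF, −78 °C) should give the racemic flavanone F3. Kinetic resolution by asymmetric transfer hydrogenation (Cp*RhCl[(R,R)-TsDPEN], HCO2H/Et3N, EtOAc, rt; the catalyst enantiomer being the one that consumes the 2R ketone) converts the unwanted enantiomer into the cis-(2R,4R)-flavan-4-ol F4. The unreacted 2S ketone is separated by chromatography, and the fallback comes back to the route at 19.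

Step 7. The phenoxide may be alkylated on oxygen instead of carbon, at the para carbon C4, or twice. The fallback replaces the intermolecular C-alkylation by a sigmatropic transfer from oxygen and sets out from 12. O-Alkylation with 4 (K2CO3, KI, CuI cat., acetone, reflux) gives the propargyl ether F5. Semi-hydrogenation (H2, Pd/CaCO3 poisoned with Pb(OAc)2, quinoline, EtOAc) gives the 1,1-dimethylallyl ether F6. Aromatic Claisen rearrangement (toluene, 110 °C) can only go to C6, since the other ortho carbon carries iodine, and delivers the linear prenyl group; the fallback comes back to the route at 13.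

**Further compounds**
F1 | step 8 | 3-(2,2-dimethyl-8-prenyl-2H-chromen-6-yl)prop-2-ynal | CC(C)=CCc1cc(C#CC=O)cc2c1OC(C)(C)C=C2
F2 | step 8 | racemic 3-(2,2-dimethyl-8-prenyl-2H-chromen-6-yl)-1-[2-hydroxy-4,6-bis(methoxymethoxy)-3-prenylphenyl]prop-2-yn-1-ol | CC(C)=CCc1cc(C#CC(O)c3c(OCOC)cc(OCOC)c(CC=C(C)C)c3O)cc2c1OC(C)(C)C=C2
F3 | step 9 | racemic 2-(2,2-dimethyl-8-prenyl-2H-chromen-6-yl)-5,7-bis(methoxymethoxy)-8-prenylchroman-4-one | CC(C)=CCc1cc(C2CC(=O)c3c(OCOC)cc(OCOC)c(CC=C(C)C)c3O2)cc2c1OC(C)(C)C=C2
F4 | step 9 | (2R,4R)-2-(2,2-dimethyl-8-prenyl-2H-chromen-6-yl)-5,7-bis(methoxymethoxy)-8-prenylchroman-4-ol | CC(C)=CCc1cc([C@H]2C[C@@H](O)c3c(OCOC)cc(OCOC)c(CC=C(C)C)c3O2)cc2c1OC(C)(C)C=C2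
F5 | step 7 | 2-iodo-1,5-bis(methoxymethoxy)-3-[(2-methylbut-3-yn-2-yl)oxy]benzene | COCOc1cc(OCOC)c(I)c(OC(C)(C)C#C)c1
F6 | step 7 | 2-iodo-1,5-bis(methoxymethoxy)-3-[(2-methylbut-3-en-2-yl)oxy]benzene | COCOc1cc(OCOC)c(I)c(OC(C)(C)C=C)c1
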